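**Retrosynthetic overview**

1. The strategy rests on C3 of the dec‑7‑enoate chain, which carries H, CH3, C2H2–C1O2CH3 and the C4 chain. This is the imprint of a [3,3] shift: the target comes from dienoate 21 by saturating C4=C5, and 21 comes from the orthoester Claisen of (S)‑dienol 17 with orthoacetate 18, which forms C2–C3.
2. Dienol 17 is assembled by a B‑alkyl Suzuki–Miyaura coupling of (E)‑iodoalkene 7 with borane 16, made in situ from vinylfuran 15.
3. Iodoalkene 7 comes from (E)‑but‑2‑enal 1 by catalytic asymmetric propargylation (carbinol centre), then zirconium‑catalysed methylalumination–iodination (E trisubstituted olefin).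
4. Vinylfuran 15 comes from 3‑bromofuran 8 and 4‑bromofuran‑2‑carbaldehyde 9 by aryllithium addition, ionic deoxygenation of the carbinol and vinylation.
5. No ring is formed in the route: ring A (the 2,4‑disubstituted furan) and ring B (the 3‑substituted furan) are both bought as bromofurans.

Key step: step 7

Remark: the target is (3R); in Claisen product 21 the same spatial arrangement at C3 is named (3S) because C4 is olefinic there. The facial sense of the (S)‑configured phosphoric acid in step 1 is assumed from the behaviour of this catalyst class with aryl and alkenyl aldehydes, and the configuration and enantiomeric purity of 4 are to be checked (Mosher esters) before material is carried on.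

**Step 1**
Reactants: 1 (E)‑but‑2‑enal; 2 allenylboronic acid pinacol ester
Product: 4 (4S,5E)‑hept‑5‑en‑1‑yn‑4‑ol, via pinacol borate ester 3 (not isolated)
Conditions: (S)‑3,3′‑bis(2,4,6‑triisopropylphenyl)‑1,1′‑binaphthyl‑2,2′‑diyl hydrogen phosphate [(S)‑TRIP, 10 mol%], 4 Å MS, toluene, 0 °C; then aq. NaHCO3
Reagents that add atoms: none
Why: Chiral phosphoric acid‑catalysed propargylboration (SE2′ transfer from the allenylboronate through a closed six‑membered transition state held by hydrogen bonding to the catalyst) should give only the 1,2‑adduct as the homopropargylic alcohol, and the (S)‑catalyst, antipode of the one that leads to (R)‑carbinols, should set C4 as (S) under catalyst control.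

**Step 2**
Reactants: 4 (4S,5E)‑hept‑5‑en‑1‑yn‑4‑ol
Product: 7 (2E,4S,6E)‑7‑iodo‑6‑methylhepta‑2,6‑dien‑4‑ol, via alkenyldimethylalane alkoxide 5 (not isolated), via dimethylaluminium alkoxide of the iodide 6 (not isolated)
Conditions: AlMe3 (3.5 equiv), Cp2ZrCl2 (0.3 equiv), CH2Cl2, 0 °C → rt; then I2 (1.5 equiv), THF, −30 → 0 °C; aq. KNaC4H4O6
Reagents that add atoms: trimethylaluminium, C[Al](C)C; iodine, II
Why: Zirconium‑catalysed methylalumination (Negishi carboalumination) adds CH3 and aluminium syn across the terminal alkyne with aluminium at the terminus while the hydroxyl is masked in the flask as its aluminium alkoxide, and iodinolysis of the C–Al bond with retention should give the (E)‑iodoalkene, leaving the internal propenyl olefin and the carbinol centre untouched.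

**Step 3**
Reactants: 8 3‑bromofuran; 9 4‑bromofuran‑2‑carbaldehyde
Product: 12 (±)‑(4‑bromofuran‑2‑yl)(furan‑3‑yl)methanol, via 3‑furyllithium 10 (not isolated), via lithium alkoxide of the carbinol 11 (not isolated)
Conditions: 8 (1.15 equiv), n‑BuLi (1.1 equiv), THF, −78 °C, 20 min; then 9 (1.0 equiv), −78 °C; H2O
Reagents that add atoms: n‑butyllithium, [Li]CCCC (its lithium stays only in 10 and 11)
Why: Bromine–lithium exchange at −78 °C gives 3‑furyllithium, which keeps its position at that temperature and undergoes 1,2‑addition to the aldehyde faster than it exchanges with the ring bromide of 9; the new carbinol centre is racemic and is removed in step 4.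

**Step 4**
Reactants: 12 (±)‑(4‑bromofuran‑2‑yl)(furan‑3‑yl)methanol
Product: 13 4‑bromo‑2‑(furan‑3‑ylmethyl)furan
Conditions: Et3SiH (3 equiv), CF3CO2H (3 equiv, added last), CH2Cl2, −20 → 0 °C
Reagents that add atoms: none
Why: Ionic hydrogenation (Kursanov–Parnes reduction): the carbocation stabilised by both furans is captured by hydride from the silane, which is present in excess before the acid is added so that alkylation of a second furan should not compete, and the ring bromide lowers the acid sensitivity of ring A.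

**Step 5**
Reactants: 13 4‑bromo‑2‑(furan‑3‑ylmethyl)furan; 14 vinylboronic acid pinacol ester
Product: 15 4‑ethenyl‑2‑(furan‑3‑ylmethyl)furan
Conditions: Pd(PPh3)4 (5 mol%), aq. K2CO3 (2 M), 1,4‑dioxane, 85 °C
Reagents that add atoms: none
Why: Suzuki–Miyaura coupling of the heteroaryl bromide with the vinylboronate runs under mild aqueous carbonate that leaves both furans and the bridging CH2 alone; the vinylfuran is to be used at once to avoid polymerisation.

**Step 6**
Reactants: 15 4‑ethenyl‑2‑(furan‑3‑ylmethyl)furan; 7 (2E,4S,6E)‑7‑iodo‑6‑methylhepta‑2,6‑dien‑4‑ol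
Product: 17 (2E,4S,6E)‑9‑[5‑(furan‑3‑ylmethyl)furan‑3‑yl]‑6‑methylnona‑2,6‑dien‑4‑ol, via B‑alkyl‑9‑BBN borane 16 (not isolated)
Conditions: 15 (1.5 equiv), 9‑BBN (0.5 M in THF, 1.4 equiv), 0 °C → rt; then aq. Cs2CO3, 7 (1.0 equiv), PdCl2(dppf) (5 mol%), AsPh3 (10 mol%), DMF, rt
Reagents that add atoms: 9‑borabicyclo[3.3.1]nonane, B1C2CCCC1CCC2 (its boron unit stays only in 16)
Why: Anti‑Markovnikov hydroboration with the bulky 9‑BBN places boron on the terminal vinyl carbon, and the B‑alkyl Suzuki–Miyaura coupling joins this primary alkyl group to the alkenyl iodide with retention of the E geometry and tolerance of the free secondary hydroxyl, so the carbinol centre is carried through unchanged.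

**Step 7**
Reactants: 17 (2E,4S,6E)‑9‑[5‑(furan‑3‑ylmethyl)furan‑3‑yl]‑6‑methylnona‑2,6‑dien‑4‑ol; 18 trimethyl orthoacetate (8 equiv)
Product: 21 methyl (3S,4E,7E)‑10‑[5‑(furan‑3‑ylmethyl)furan‑3‑yl]‑3,7‑dimethyldeca‑4,7‑dienoate, via mixed orthoester 19 (not isolated), via ketene acetal 20 (not isolated)
Conditions: EtCO2H (10 mol%), xylene, 130 °C, MeOH distilled off
Reagents that add atoms: none
Why: Acid‑catalysed exchange of one methoxy group of 18 for the carbinol oxygen gives 19, loss of methanol gives ketene acetal 20, and 20 undergoes a concerted suprafacial [3,3]‑sigmatropic shift that trades the C5–O bond (ester numbering) for the C2–C3 bond. This is the Johnson orthoester Claisen rearrangement of a secondary (E)‑allylic alcohol, a known reaction type; no ring is closed, the six‑membered array existing only in the chair transition state. The new C3 stereocentre is controlled by the (S)‑carbinol centre together with the E geometry of the propenyl group: in the chair with the C6 chain equatorial the new bond forms on the face of the allyl unit from which oxygen departs, which gives (3S) and an E C4=C5 olefin. The selectivity needed is that equatorial placement, since an axial chain would give the 4Z isomer with the opposite C3 configuration; it is secured by the 1,3‑diaxial clash between an axial chain and the methoxy group of the ketene acetal. Only the propenyl olefin is allylic to the oxygen, so the C7=C8 olefin cannot take part, and catalytic propionic acid is too weak to attack the alkylfurans.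

**Step 8**
Reactants: 21 methyl (3S,4E,7E)‑10‑[5‑(furan‑3‑ylmethyl)furan‑3‑yl]‑3,7‑dimethyldeca‑4,7‑dienoate
Product: 22 methyl (3R,7E)‑10‑[5‑(furan‑3‑ylmethyl)furan‑3‑yl]‑3,7‑dimethyldec‑7‑enoate
Conditions: 2‑nitrobenzenesulfonyl hydrazide (NBSH, 5 equiv in portions), Et3N, CH2Cl2, rt
Reagents that add atoms: none
Why: Diimide reduction: diimide made in the flask transfers two hydrogens in a concerted syn fashion at rates that fall steeply with olefin substitution, so the 1,2‑disubstituted C4=C5 olefin should be saturated while the trisubstituted C7=C8 olefin, the ester and both aromatic furans remain, and C3 is not touched (its descriptor changes from S to R only because C4 becomes saturated).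

**Compound list**

1 | (E)‑but‑2‑enal | C/C=C/C=O | starting material
2 | allenylboronic acid pinacol ester (4,4,5,5‑tetramethyl‑2‑(propa‑1,2‑dienyl)‑1,3,2‑dioxaborolane) | C=C=CB1OC(C)(C)C(C)(C)O1 | starting material
3 | 2‑{[(4S,5E)‑hept‑5‑en‑1‑yn‑4‑yl]oxy}‑4,4,5,5‑tetramethyl‑1,3,2‑dioxaborolane | C/C=C/[C@@H](OB1OC(C)(C)C(C)(C)O1)CC#C | intermediate
4 | (4S,5E)‑hept‑5‑en‑1‑yn‑4‑ol | C/C=C/[C@@H](O)CC#C | intermediate
5 | {(1E,4S,5E)‑4‑[(dimethylalumanyl)oxy]‑2‑methylhepta‑1,5‑dien‑1‑yl}dimethylalumane | C/C=C/[C@@H](O[Al](C)C)C/C(C)=C/[Al](C)C | intermediate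
6 | dimethylaluminium (2E,4S,6E)‑7‑iodo‑6‑methylhepta‑2,6‑dien‑4‑olate | C/C=C/[C@@H](O[Al](C)C)C/C(C)=C/I | intermediate
7 | (2E,4S,6E)‑7‑iodo‑6‑methylhepta‑2,6‑dien‑4‑ol | C/C=C/[C@@H](O)C/C(C)=C/I | intermediate
8 | 3‑bromofuran | Brc1ccoc1 | starting material
9 | 4‑bromofuran‑2‑carbaldehyde | O=Cc1cc(Br)co1 | starting material
10 | 3‑furyllithium | [Li]c1ccoc1 | intermediate
11 | lithium (4‑bromofuran‑2‑yl)(furan‑3‑yl)methanolate | [Li]OC(c1cc(Br)co1)c1ccoc1 | intermediate
12 | (±)‑(4‑bromofuran‑2‑yl)(furan‑3‑yl)methanol | OC(c1cc(Br)co1)c1ccoc1 | intermediate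
13 | 4‑bromo‑2‑(furan‑3‑ylmethyl)furan | Brc1coc(Cc2ccoc2)c1 | intermediate
14 | vinylboronic acid pinacol ester (2‑ethenyl‑4,4,5,5‑tetramethyl‑1,3,2‑dioxaborolane) | C=CB1OC(C)(C)C(C)(C)O1 | starting material
15 | 4‑ethenyl‑2‑(furan‑3‑ylmethyl)furan | C=Cc1coc(Cc2ccoc2)c1 | intermediate
16 | 9‑{2‑[5‑(furan‑3‑ylmethyl)furan‑3‑yl]ethyl}‑9‑borabicyclo[3.3.1]nonane | B1(CCc2coc(Cc3ccoc3)c2)C2CCCC1CCC2 | intermediate
17 | (2E,4S,6E)‑9‑[5‑(furan‑3‑ylmethyl)furan‑3‑yl]‑6‑methylnona‑2,6‑dien‑4‑ol | C/C=C/[C@@H](O)C/C(C)=C/CCc1coc(Cc2ccoc2)c1 | intermediate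
18 | trimethyl orthoacetate | CC(OC)(OC)OC | starting material
19 | 4‑[(3E,6S,7E)‑6‑(1,1‑dimethoxyethoxy)‑4‑methylnona‑3,7‑dien‑1‑yl]‑2‑(furan‑3‑ylmethyl)furan | C/C=C/[C@@H](OC(C)(OC)OC)C/C(C)=C/CCc1coc(Cc2ccoc2)c1 | intermediate
20 | 2‑(furan‑3‑ylmethyl)‑4‑{(3E,6S,7E)‑6‑[(1‑methoxyethenyl)oxy]‑4‑methylnona‑3,7‑dien‑1‑yl}furan | C/C=C/[C@@H](OC(=C)OC)C/C(C)=C/CCc1coc(Cc2ccoc2)c1 | intermediate
21 | methyl (3S,4E,7E)‑10‑[5‑(furan‑3‑ylmethyl)furan‑3‑yl]‑3,7‑dimethyldeca‑4,7‑dienoate | COC(=O)C[C@H](C)/C=C/C/C(C)=C/CCc1coc(Cc2ccoc2)c1 | intermediate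
22 | methyl (3R,7E)‑10‑[5‑(furan‑3‑ylmethyl)furan‑3‑yl]‑3,7‑dimethyldec‑7‑enoate | COC(=O)C[C@H](C)CCC/C(C)=C/CCc1coc(Cc2ccoc2)c1 | target

**Step count**

Total: 8 steps. Longest linear sequence: 6 steps (steps 3, 4, 5, 6, 7, 8 from 3‑bromofuran); the branch from (E)‑but‑2‑enal (steps 1 and 2) joins at step 6.

**Steps most likely to fail**

Step 4. The risk is acid‑induced oligomerisation or ring alkylation of the furans while the carbinol is ionised, before hydride capture. The fallback sets out from 12 and avoids acid and carbocations altogether. Oxidation with MnO2 (CH2Cl2, rt) should give (4‑bromofuran‑2‑yl)(furan‑3‑yl)methanone F1. Wolff–Kishner reduction in the Huang‑Minlon manner (N2H4·H2O, KOH, diethylene glycol, 120 → 190 °C) should then pass through [(4‑bromofuran‑2‑yl)(furan‑3‑yl)methylidene]hydrazine F2, which loses nitrogen under the hot base. The fallback comes back to the route at 13.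

Step 8. The risk is loss of chemoselectivity: partial saturation of the C7=C8 olefin when excess diimide is needed to drive the hindered, allylically branched C4=C5 olefin to completion. The fallback reorders the events so that the reduction is done before the chains are joined, and it sets out from iodide 7.
- The same orthoester Claisen (18, EtCO2H cat., 130 °C) should pass through (1E,4S,5E)‑4‑(1,1‑dimethoxyethoxy)‑1‑iodo‑2‑methylhepta‑1,5‑diene F3 and (1E,4S,5E)‑1‑iodo‑4‑[(1‑methoxyethenyl)oxy]‑2‑methylhepta‑1,5‑diene F4 to methyl (3S,4E,7E)‑8‑iodo‑3,7‑dimethylocta‑4,7‑dienoate F5.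
- Diimide (NBSH, Et3N) then meets one simple disubstituted olefin beside a trisubstituted iodoalkene and should give methyl (3R,7E)‑8‑iodo‑3,7‑dimethyloct‑7‑enoate F6.
- B‑alkyl Suzuki–Miyaura coupling of F6 with borane 16 (PdCl2(dppf), AsPh3, aq. K3PO4 to spare the ester, DMF, rt) comes back to the route at target 22.

Step 7. The risks are thermal or acid‑induced erosion of the substrate (dehydration of the carbinol towards a triene, furan decomposition at 130 °C) and incomplete chair control. Incomplete chair control would give some 4Z isomer with the opposite C3 configuration; this isomer has to be removed on AgNO3‑impregnated silica before step 8, because reduction would turn it into the enantiomer of the target. The fallback keeps the C2–C3 disconnection but runs it cold under base as an Ireland–Claisen rearrangement, setting out from 17.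
- Acetylation (Ac2O, pyridine, DMAP cat.) should give (2E,4S,6E)‑9‑[5‑(furan‑3‑ylmethyl)furan‑3‑yl]‑6‑methylnona‑2,6‑dien‑4‑yl acetate F7.
- LiN(i‑Pr)2 and Me3SiCl in THF at −78 °C should give 2‑(furan‑3‑ylmethyl)‑4‑[(3E,6S,7E)‑4‑methyl‑6‑({1‑[(trimethylsilyl)oxy]ethenyl}oxy)nona‑3,7‑dien‑1‑yl]furan F8.
- On warming to rt, F8 should rearrange through the same chair to trimethylsilyl (3S,4E,7E)‑10‑[5‑(furan‑3‑ylmethyl)furan‑3‑yl]‑3,7‑dimethyldeca‑4,7‑dienoate F9.
- Aqueous work‑up gives (3S,4E,7E)‑10‑[5‑(furan‑3‑ylmethyl)furan‑3‑yl]‑3,7‑dimethyldeca‑4,7‑dienoic acid F10, and methylation with Me3SiCHN2 (toluene/MeOH, rt) comes back to the route at 21.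

**Further compounds**

F1 | step 4 | (4‑bromofuran‑2‑yl)(furan‑3‑yl)methanone | O=C(c1cc(Br)co1)c1ccoc1
F2 | step 4 | [(4‑bromofuran‑2‑yl)(furan‑3‑yl)methylidene]hydrazine | NN=C(c1cc(Br)co1)c1ccoc1
F3 | step 8 | (1E,4S,5E)‑4‑(1,1‑dimethoxyethoxy)‑1‑iodo‑2‑methylhepta‑1,5‑diene | C/C=C/[C@@H](OC(C)(OC)OC)C/C(C)=C/I
F4 | step 8 | (1E,4S,5E)‑1‑iodo‑4‑[(1‑methoxyethenyl)oxy]‑2‑methylhepta‑1,5‑diene | C/C=C/[C@@H](OC(=C)OC)C/C(C)=C/I
F5 | step 8 | methyl (3S,4E,7E)‑8‑iodo‑3,7‑dimethylocta‑4,7‑dienoate | COC(=O)C[C@H](C)/C=C/C/C(C)=C/I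
F6 | step 8 | methyl (3R,7E)‑8‑iodo‑3,7‑dimethyloct‑7‑enoate | COC(=O)C[C@H](C)CCC/C(C)=C/I
F7 | step 7 | (2E,4S,6E)‑9‑[5‑(furan‑3‑ylmethyl)furan‑3‑yl]‑6‑methylnona‑2,6‑dien‑4‑yl acetate | C/C=C/[C@@H](OC(C)=O)C/C(C)=C/CCc1coc(Cc2ccoc2)c1
F8 | step 7 | 2‑(furan‑3‑ylmethyl)‑4‑[(3E,6S,7E)‑4‑methyl‑6‑({1‑[(trimethylsilyl)oxy]ethenyl}oxy)nona‑3,7‑dien‑1‑yl]furan | C/C=C/[C@@H](OC(=C)O[Si](C)(C)C)C/C(C)=C/CCc1coc(Cc2ccoc2)c1
F9 | step 7 | trimethylsilyl (3S,4E,7E)‑10‑[5‑(furan‑3‑ylmethyl)furan‑3‑yl]‑3,7‑dimethyldeca‑4,7‑dienoate | C[Si](C)(C)OC(=O)C[C@H](C)/C=C/C/C(C)=C/CCc1coc(Cc2ccoc2)c1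
F10 | step 7 | (3S,4E,7E)‑10‑[5‑(furan‑3‑ylmethyl)furan‑3‑yl]‑3,7‑dimethyldeca‑4,7‑dienoic acid | OC(=O)C[C@H](C)/C=C/C/C(C)=C/CCc1coc(Cc2ccoc2)c1
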